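The route rests on a biomimetic bisabolane ring closure (bisabolane locants): the cyclohexane ring is closed between its CH2 (C1) and the CH (C6) that bears the exocyclic C7=C14 methylene. An acyclic 2-methyl-2-vinyloxirane (C1=C2–C3–C4 epoxide) is ionized and its allyl terminus C1 is captured in SN2′ fashion by a tethered allylsilane (C6=C7–C14–Si). One operation builds the carbocycle, the C6 stereocentre trans to the C5 oxygen, the C2=C3 ring alkene, the C7=C14 methylene and the C4 oxygen, features that map onto the epoxy ketone and side chain of the target. The precursor is assembled convergently by a Nozaki–Hiyama–Kishi coupling.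

Key step: step 10

Remark on locants: the Why lines use bisabolane numbering: ring C1 (CH2), C2, C3 (bears methyl C15), C4, C5, C6; side chain C7 (bears C14), C8, C9, C10, C11.

Remark on the chemistry: compounds 1 and 5, angelic acid, 3-methylbut-2-enoyl chloride and the ProPhenol ligand are taken as commercial; the (R,R) antipode of ProPhenol is assumed to give the S carbinol in step 5, and its mirror image is used if it does not.

Step 1
Reactants: 1 (2Z)-3-methylpent-2-en-4-yn-1-ol
Product: 2 (2Z)-3-methylpenta-2,4-dien-1-ol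
Conditions: H2 (1 atm), Pd/CaCO3 poisoned with Pb(OAc)2 (Lindlar catalyst), quinoline, EtOAc, 0 °C
Reagents that add atoms: none
Why: Lindlar partial hydrogenation should reduce the terminal alkyne to the vinyl group and stop there, leaving the Z-trisubstituted alkene and its geometry untouched.

Step 2
Reactants: 2 (2Z)-3-methylpenta-2,4-dien-1-ol
Product: 3 [(2S,3R)-3-ethenyl-3-methyloxiran-2-yl]methanol
Conditions: Ti(OiPr)4 (10 mol %), L-(+)-diisopropyl tartrate (12 mol %), t-BuOOH (in decane), 4 Å molecular sieves, CH2Cl2, −20 °C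
Reagents that add atoms: tert-butyl hydroperoxide CC(C)(C)OO
Why: Katsuki–Sharpless asymmetric epoxidation should oxidize only the allylic C3=C4 bond; the L-(+)-tartrate sets C4 (S) and C3 (R) as it does for nerol, and syn addition to the Z alkene keeps the vinyl group cis to the carbinol arm.

Step 3
Reactants: 3 [(2S,3R)-3-ethenyl-3-methyloxiran-2-yl]methanol
Product: 4 (2R,3R)-3-ethenyl-3-methyloxirane-2-carbaldehyde
Conditions: Dess–Martin periodinane, NaHCO3, CH2Cl2, 0 °C; used crude
Reagents that add atoms: none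
Why: Dess–Martin oxidation under bicarbonate buffer should give the aldehyde without opening the acid-labile vinyl epoxide or touching its stereocentres.

Step 4
Reactants: 5 4-methylpent-3-en-1-ol
Product: 6 4-methylpent-3-enal
Conditions: Dess–Martin periodinane, NaHCO3, CH2Cl2, 0 °C; used as crude solution
Reagents that add atoms: none
Why: Dess–Martin oxidation under buffered, non-basic conditions should give the β,γ-unsaturated aldehyde without migration of the double bond into conjugation.

Step 5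
Reactants: 6 4-methylpent-3-enal
Product: 8 (3S)-6-methylhept-5-en-1-yn-3-ol, via silylated propargylic alcohol 7 (not isolated)
Conditions: Me3SiC≡CH, Me2Zn, (R,R)-ProPhenol (10 mol %), Ph3P=O (20 mol %), toluene, 0–4 °C; then K2CO3 (cat.), MeOH, rt; aq. NH4Cl work-up
Reagents that add atoms: ethynyltrimethylsilane C#C[Si](C)(C)C
Why: Trost zinc–ProPhenol asymmetric alkynylation should add the zinc acetylide to one aldehyde face inside the chiral dinuclear zinc pocket and so set C8 (S); the amine-free cold conditions spare the β,γ-alkene and methanolysis cleaves the alkynyl C–Si bond.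

Step 6
Reactants: 8 (3S)-6-methylhept-5-en-1-yn-3-ol
Product: 10 (1E,3S)-1-iodo-6-methyl-2-[(trimethylsilyl)methyl]hepta-1,5-dien-3-ol, via alkenylmagnesium chelate 9 (not isolated)
Conditions: Me3SiCH2MgCl (3.5 equiv), CuI (20 mol %), THF/Et2O, 0 °C to rt; then I2, THF, −40 to 0 °C
Reagents that add atoms: (trimethylsilyl)methylmagnesium chloride C[Si](C)(C)C[Mg]Cl; iodine II
Why: Duboudin copper-catalysed carbomagnesiation directed by the magnesium alkoxide should add anti, placing CH2SiMe3 on C7 and magnesium on C6 cis to C8 in a five-membered chelate; iodinolysis with retention gives the E iodide.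

Step 7
Reactants: 10 (1E,3S)-1-iodo-6-methyl-2-[(trimethylsilyl)methyl]hepta-1,5-dien-3-ol
Product: 11 (1E,3S)-1-iodo-6-methyl-2-[(trimethylsilyl)methyl]hepta-1,5-dien-3-yl (2Z)-2-methylbut-2-enoate
Conditions: angelic acid, 2,4,6-trichlorobenzoyl chloride, Et3N, toluene, rt; then 10, toluene, 80 °C
Reagents that add atoms: angelic acid C/C=C(/C)C(=O)O
Why: Yamaguchi mixed-anhydride esterification should acylate the secondary alcohol with angelic acid under conditions known to avoid Z to E isomerization of the acyl group; C8 is not touched.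

Step 8
Reactants: 11 (1E,3S)-1-iodo-6-methyl-2-[(trimethylsilyl)methyl]hepta-1,5-dien-3-yl (2Z)-2-methylbut-2-enoate; 4 (2R,3R)-3-ethenyl-3-methyloxirane-2-carbaldehyde
Product: 12 (1S,2E,4S)-1-[(2S,3R)-3-ethenyl-3-methyloxiran-2-yl]-1-hydroxy-7-methyl-3-[(trimethylsilyl)methyl]octa-2,6-dien-4-yl (2Z)-2-methylbut-2-enoate
Conditions: CrCl2 (4 equiv), NiCl2 (1 mol %), DMSO/THF, rt; chromatography on Et3N-deactivated silica
Reagents that add atoms: none
Why: Nozaki–Hiyama–Kishi coupling: the alkenylchromium reagent should add only to the aldehyde and tolerate ester, epoxide and allylsilane; Felkin–Anh attack anti to the epoxide C4–O bond should set C5 (S) in the erythro adduct, the minor C5 epimer being removed by chromatography.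

Step 9
Reactants: 12 (1S,2E,4S)-1-[(2S,3R)-3-ethenyl-3-methyloxiran-2-yl]-1-hydroxy-7-methyl-3-[(trimethylsilyl)methyl]octa-2,6-dien-4-yl (2Z)-2-methylbut-2-enoate
Product: 13 (1S,2E,4S)-1-[(2S,3R)-3-ethenyl-3-methyloxiran-2-yl]-7-methyl-1-[(triethylsilyl)oxy]-3-[(trimethylsilyl)methyl]octa-2,6-dien-4-yl (2Z)-2-methylbut-2-enoate
Conditions: Et3SiCl, imidazole, CH2Cl2, 0 °C
Reagents that add atoms: chlorotriethylsilane CC[Si](Cl)(CC)CC
Why: Silylation under basic conditions should mask the C5 hydroxyl, which would otherwise capture the allyl cation as a cyclic ether; no stereocentre is affected.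

Step 10
Reactants: 13 (1S,2E,4S)-1-[(2S,3R)-3-ethenyl-3-methyloxiran-2-yl]-7-methyl-1-[(triethylsilyl)oxy]-3-[(trimethylsilyl)methyl]octa-2,6-dien-4-yl (2Z)-2-methylbut-2-enoate
Product: 15 (3S)-2-[(1S,5R,6S)-5,6-dihydroxy-4-methylcyclohex-3-en-1-yl]-6-methylhepta-1,5-dien-3-yl (2Z)-2-methylbut-2-enoate, via bis-silyl ether 14 (not isolated)
Conditions: Me3SiOTf (10 mol %), 2,6-di-tert-butyl-4-methylpyridine (20 mol %), CH2Cl2, −78 °C; then PPTS (cat.), MeOH, rt
Reagents that add atoms: none
Why: Me3SiOTf silylates the epoxide oxygen, the tertiary allylic C3–O bond ionizes, the allyl terminus C1 is attacked by the allylsilane carbon C6, and the β-silyl cation at C7 gives up Me3Si+ to form the C7=C14 methylene (net silyl transfer to the C4 oxygen, which carries the chain). The closest known reactions are Lewis-acid epoxy-allylsilane cyclizations and allylsilane-terminated cyclizations of allylic cations (intramolecular Hosomi–Sakurai alkylation), used here in the vinylogous SN2′ sense of the biosynthetic farnesyl-to-bisabolyl closure. The carbocycle closes in a 6-exo-trig mode on the allylsilane alkene and a 6-endo mode on the allyl unit, and attack at the other terminus C3 would need a four-membered ring, so ring size fixes the regiochemistry. The new stereocentre C6 is controlled by C5: in the chair-like transition state H-5 eclipses the C6=C7 bond (least A(1,3) strain), the C5 silyloxy group and the C7 residue are both equatorial, and C6 should form trans to the C5 oxygen. The cis relation of vinyl group and C5 on the epoxide (from the Z dienol) lets C1 reach C6, and the erythro C4 oxygen sits axial on the face of the new bond without clash. The step needs ionization of the epoxide in preference to the allylic silyl ether and ester, which its ring strain and tertiary allylic C–O bond should secure at −78 °C with catalytic Lewis acid and a hindered base.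

Step 11
Reactants: 15 (3S)-2-[(1S,5R,6S)-5,6-dihydroxy-4-methylcyclohex-3-en-1-yl]-6-methylhepta-1,5-dien-3-yl (2Z)-2-methylbut-2-enoate
Product: 16 (3S)-2-[(1S,6S)-6-hydroxy-4-methyl-5-oxocyclohex-3-en-1-yl]-6-methylhepta-1,5-dien-3-yl (2Z)-2-methylbut-2-enoate
Conditions: MnO2 (activated, excess), CH2Cl2, rt
Reagents that add atoms: none
Why: MnO2 should oxidize the allylic C4 alcohol selectively over the saturated C5 alcohol, which removes the C4 centre of the unwanted cis configuration and gives the α′-hydroxy enone.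

Step 12
Reactants: 16 (3S)-2-[(1S,6S)-6-hydroxy-4-methyl-5-oxocyclohex-3-en-1-yl]-6-methylhepta-1,5-dien-3-yl (2Z)-2-methylbut-2-enoate
Product: 17 (1S,6S)-3-methyl-6-{(3S)-6-methyl-3-[(2Z)-2-methylbut-2-enoyloxy]hepta-1,5-dien-2-yl}-2-oxocyclohex-3-en-1-yl 3-methylbut-2-enoate
Conditions: 3-methylbut-2-enoyl chloride, pyridine, DMAP (cat.), CH2Cl2, 0 °C
Reagents that add atoms: 3-methylbut-2-enoyl chloride CC(C)=CC(=O)Cl
Why: Pyridine/DMAP acylation of the secondary α-ketol should install the senecioate; the equatorial C5 configuration trans to C6 is also the thermodynamic one, so C5 is not at risk.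

Step 13
Reactants: 17 (1S,6S)-3-methyl-6-{(3S)-6-methyl-3-[(2Z)-2-methylbut-2-enoyloxy]hepta-1,5-dien-2-yl}-2-oxocyclohex-3-en-1-yl 3-methylbut-2-enoate
Product: 18 (1S,2S,6S)-2-hydroxy-3-methyl-6-{(3S)-6-methyl-3-[(2Z)-2-methylbut-2-enoyloxy]hepta-1,5-dien-2-yl}cyclohex-3-en-1-yl 3-methylbut-2-enoate
Conditions: NaBH4, CeCl3·7H2O, MeOH, −78 °C; quench cold with aq. NH4Cl
Reagents that add atoms: none
Why: Luche reduction is 1,2-selective, and axial hydride delivery should give the equatorial C4 alcohol trans to the C5 ester and cis to the C6 substituent (the cis-carveol pattern); the cold quench limits acyl migration.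

Step 14
Reactants: 18 (1S,2S,6S)-2-hydroxy-3-methyl-6-{(3S)-6-methyl-3-[(2Z)-2-methylbut-2-enoyloxy]hepta-1,5-dien-2-yl}cyclohex-3-en-1-yl 3-methylbut-2-enoate
Product: 19 (1R,2R,3S,4S,6S)-2-hydroxy-1-methyl-4-{(3S)-6-methyl-3-[(2Z)-2-methylbut-2-enoyloxy]hepta-1,5-dien-2-yl}-7-oxabicyclo[4.1.0]heptan-3-yl 3-methylbut-2-enoate
Conditions: VO(acac)2 (5 mol %), t-BuOOH (in decane), CH2Cl2, 0 °C to rt
Reagents that add atoms: tert-butyl hydroperoxide CC(C)(C)OO
Why: Hydroxyl-directed vanadium-catalysed epoxidation (Sharpless–Michaelson) should deliver oxygen to the C2=C3 bond on the face of the C4 hydroxyl, setting C2 and C3 cis to the C6 side chain, and leave the prenyl, methylene and enoate alkenes alone.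

Step 15
Reactants: 19 (1R,2R,3S,4S,6S)-2-hydroxy-1-methyl-4-{(3S)-6-methyl-3-[(2Z)-2-methylbut-2-enoyloxy]hepta-1,5-dien-2-yl}-7-oxabicyclo[4.1.0]heptan-3-yl 3-methylbut-2-enoate
Product: 20 (1S,3S,4S,6S)-1-methyl-4-{(3S)-6-methyl-3-[(2Z)-2-methylbut-2-enoyloxy]hepta-1,5-dien-2-yl}-2-oxo-7-oxabicyclo[4.1.0]heptan-3-yl 3-methylbut-2-enoate
Conditions: Dess–Martin periodinane, NaHCO3, CH2Cl2, 0 °C to rt
Reagents that add atoms: none
Why: Dess–Martin oxidation of the secondary epoxy alcohol should give the epoxy ketone under neutral conditions that neither epimerize C5 nor isomerize the angelate.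

Compound list
1 | (2Z)-3-methylpent-2-en-4-yn-1-ol | OC/C=C(/C)C#C | starting material
2 | (2Z)-3-methylpenta-2,4-dien-1-ol | OC/C=C(/C)C=C | intermediate
3 | [(2S,3R)-3-ethenyl-3-methyloxiran-2-yl]methanol | OC[C@@H]1O[C@]1(C)C=C | intermediate
4 | (2R,3R)-3-ethenyl-3-methyloxirane-2-carbaldehyde | O=C[C@@H]1O[C@]1(C)C=C | intermediate
5 | 4-methylpent-3-en-1-ol | CC(C)=CCCO | starting material
6 | 4-methylpent-3-enal | CC(C)=CCC=O | intermediate
7 | (3S)-6-methyl-1-(trimethylsilyl)hept-5-en-1-yn-3-ol | CC(C)=CC[C@H](O)C#C[Si](C)(C)C | intermediate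
8 | (3S)-6-methylhept-5-en-1-yn-3-ol | CC(C)=CC[C@H](O)C#C | intermediate
9 | chloromagnesium (1E,3S)-1-(chloromagnesio)-6-methyl-2-[(trimethylsilyl)methyl]hepta-1,5-dien-3-olate | CC(C)=CC[C@H](O[Mg]Cl)/C(C[Si](C)(C)C)=C\[Mg]Cl | intermediate
10 | (1E,3S)-1-iodo-6-methyl-2-[(trimethylsilyl)methyl]hepta-1,5-dien-3-ol | CC(C)=CC[C@H](O)/C(C[Si](C)(C)C)=C\I | intermediate
11 | (1E,3S)-1-iodo-6-methyl-2-[(trimethylsilyl)methyl]hepta-1,5-dien-3-yl (2Z)-2-methylbut-2-enoate | CC(C)=CC[C@H](OC(=O)/C(C)=C\C)/C(C[Si](C)(C)C)=C\I | intermediate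
12 | (1S,2E,4S)-1-[(2S,3R)-3-ethenyl-3-methyloxiran-2-yl]-1-hydroxy-7-methyl-3-[(trimethylsilyl)methyl]octa-2,6-dien-4-yl (2Z)-2-methylbut-2-enoate | CC(C)=CC[C@H](OC(=O)/C(C)=C\C)/C(C[Si](C)(C)C)=C\[C@H](O)[C@@H]1O[C@]1(C)C=C | intermediate
13 | (1S,2E,4S)-1-[(2S,3R)-3-ethenyl-3-methyloxiran-2-yl]-7-methyl-1-[(triethylsilyl)oxy]-3-[(trimethylsilyl)methyl]octa-2,6-dien-4-yl (2Z)-2-methylbut-2-enoate | CC(C)=CC[C@H](OC(=O)/C(C)=C\C)/C(C[Si](C)(C)C)=C\[C@H](O[Si](CC)(CC)CC)[C@@H]1O[C@]1(C)C=C | intermediate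
14 | (3S)-6-methyl-2-{(1S,5R,6S)-4-methyl-6-[(triethylsilyl)oxy]-5-[(trimethylsilyl)oxy]cyclohex-3-en-1-yl}hepta-1,5-dien-3-yl (2Z)-2-methylbut-2-enoate | C=C([C@H](CC=C(C)C)OC(=O)/C(C)=C\C)[C@@H]1CC=C(C)[C@@H](O[Si](C)(C)C)[C@H]1O[Si](CC)(CC)CC | intermediate
15 | (3S)-2-[(1S,5R,6S)-5,6-dihydroxy-4-methylcyclohex-3-en-1-yl]-6-methylhepta-1,5-dien-3-yl (2Z)-2-methylbut-2-enoate | C=C([C@H](CC=C(C)C)OC(=O)/C(C)=C\C)[C@@H]1CC=C(C)[C@@H](O)[C@H]1O | intermediate
16 | (3S)-2-[(1S,6S)-6-hydroxy-4-methyl-5-oxocyclohex-3-en-1-yl]-6-methylhepta-1,5-dien-3-yl (2Z)-2-methylbut-2-enoate | C=C([C@H](CC=C(C)C)OC(=O)/C(C)=C\C)[C@@H]1CC=C(C)C(=O)[C@H]1O | intermediate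
17 | (1S,6S)-3-methyl-6-{(3S)-6-methyl-3-[(2Z)-2-methylbut-2-enoyloxy]hepta-1,5-dien-2-yl}-2-oxocyclohex-3-en-1-yl 3-methylbut-2-enoate | C=C([C@H](CC=C(C)C)OC(=O)/C(C)=C\C)[C@@H]1CC=C(C)C(=O)[C@H]1OC(=O)C=C(C)C | intermediate
18 | (1S,2S,6S)-2-hydroxy-3-methyl-6-{(3S)-6-methyl-3-[(2Z)-2-methylbut-2-enoyloxy]hepta-1,5-dien-2-yl}cyclohex-3-en-1-yl 3-methylbut-2-enoate | C=C([C@H](CC=C(C)C)OC(=O)/C(C)=C\C)[C@@H]1CC=C(C)[C@H](O)[C@H]1OC(=O)C=C(C)C | intermediate
19 | (1R,2R,3S,4S,6S)-2-hydroxy-1-methyl-4-{(3S)-6-methyl-3-[(2Z)-2-methylbut-2-enoyloxy]hepta-1,5-dien-2-yl}-7-oxabicyclo[4.1.0]heptan-3-yl 3-methylbut-2-enoate | C=C([C@H](CC=C(C)C)OC(=O)/C(C)=C\C)[C@@H]1C[C@@H]2O[C@]2(C)[C@H](O)[C@H]1OC(=O)C=C(C)C | intermediate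
20 | (1S,3S,4S,6S)-1-methyl-4-{(3S)-6-methyl-3-[(2Z)-2-methylbut-2-enoyloxy]hepta-1,5-dien-2-yl}-2-oxo-7-oxabicyclo[4.1.0]heptan-3-yl 3-methylbut-2-enoate | C=C([C@H](CC=C(C)C)OC(=O)/C(C)=C\C)[C@@H]1C[C@@H]2O[C@]2(C)C(=O)[C@H]1OC(=O)C=C(C)C | target

Total step count: 15. Longest linear sequence: 12 steps (from 5 through steps 4 to 15); the branch from 1 (steps 1 to 3) joins at step 8.

Steps most likely to fail

Step 10 may fail because the ionized epoxide collapses by hydride shift or proton loss, or because the allylic C5 silyloxy group is expelled with loss of silicon, before the C1–C6 bond forms. The fallback sets out from 13 and comes back at 15. The epoxide would first be opened with LiBr and AcOH in THF at 0 °C to the tertiary allylic bromohydrin (4S,5S,6E,8S)-3-bromo-4-hydroxy-3,11-dimethyl-5-[(triethylsilyl)oxy]-7-[(trimethylsilyl)methyl]dodeca-1,6,10-trien-8-yl (2Z)-2-methylbut-2-enoate F1; its 1,4-isomer ionizes to the same cation. The allyl cation would then be generated by halide abstraction with AgOTf and 2,6-di-tert-butyl-4-methylpyridine in CH2Cl2 at −78 °C, without a silylating Lewis acid (silver-assisted Hosomi–Sakurai alkylation). This should give the cyclized mono-silyl ether (3S)-2-{(1S,5R,6S)-5-hydroxy-4-methyl-6-[(triethylsilyl)oxy]cyclohex-3-en-1-yl}-6-methylhepta-1,5-dien-3-yl (2Z)-2-methylbut-2-enoate F2, and PPTS in MeOH would remove the triethylsilyl group to give 15.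

Step 8 may fail through poor facial selectivity in the addition of the alkenylchromium reagent to the α,β-epoxy aldehyde, so that the C5 epimers form in comparable amounts. The fallback sets out from 12 as the C5 epimer mixture and comes back at 12. Dess–Martin oxidation would give the epoxy enone (2E,4S)-1-[(2R,3R)-3-ethenyl-3-methyloxiran-2-yl]-7-methyl-1-oxo-3-[(trimethylsilyl)methyl]octa-2,6-dien-4-yl (2Z)-2-methylbut-2-enoate F3. Chelation-controlled 1,2-reduction with Zn(BH4)2 in Et2O at −20 °C, which converts α,β-epoxy ketones into the erythro alcohols, should then return 12 as the 5S epimer.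

Step 5 may fail through migration of the β,γ-double bond of 6 into conjugation, aldol self-condensation of the unbranched aldehyde, or low enantioselectivity. The fallback sets out from 6 and comes back at 8. Addition of LiC≡CSiMe3 in THF at −78 °C would give the racemic alcohol (3RS)-6-methyl-1-(trimethylsilyl)hept-5-en-1-yn-3-ol F4, and Dess–Martin oxidation the ynone 6-methyl-1-(trimethylsilyl)hept-5-en-1-yn-3-one F5. Noyori transfer hydrogenation with RuCl[(S,S)-TsDPEN](p-cymene) in i-PrOH should set the S carbinol and give 7, which K2CO3 in MeOH desilylates to 8.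

Further compounds
F1 | step 10 | (4S,5S,6E,8S)-3-bromo-4-hydroxy-3,11-dimethyl-5-[(triethylsilyl)oxy]-7-[(trimethylsilyl)methyl]dodeca-1,6,10-trien-8-yl (2Z)-2-methylbut-2-enoate | CC(C)=CC[C@H](OC(=O)/C(C)=C\C)/C(C[Si](C)(C)C)=C\[C@H](O[Si](CC)(CC)CC)[C@H](O)C(C)(Br)C=C
F2 | step 10 | (3S)-2-{(1S,5R,6S)-5-hydroxy-4-methyl-6-[(triethylsilyl)oxy]cyclohex-3-en-1-yl}-6-methylhepta-1,5-dien-3-yl (2Z)-2-methylbut-2-enoate | C=C([C@H](CC=C(C)C)OC(=O)/C(C)=C\C)[C@@H]1CC=C(C)[C@@H](O)[C@H]1O[Si](CC)(CC)CC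
F3 | step 8 | (2E,4S)-1-[(2R,3R)-3-ethenyl-3-methyloxiran-2-yl]-7-methyl-1-oxo-3-[(trimethylsilyl)methyl]octa-2,6-dien-4-yl (2Z)-2-methylbut-2-enoate | CC(C)=CC[C@H](OC(=O)/C(C)=C\C)/C(C[Si](C)(C)C)=C\C(=O)[C@@H]1O[C@]1(C)C=C
F4 | step 5 | (3RS)-6-methyl-1-(trimethylsilyl)hept-5-en-1-yn-3-ol | CC(C)=CCC(O)C#C[Si](C)(C)C
F5 | step 5 | 6-methyl-1-(trimethylsilyl)hept-5-en-1-yn-3-one | CC(C)=CCC(=O)C#C[Si](C)(C)C
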